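Open a ledger on J before you look at any clock.

in all of them: time 80 s
- teal: G 0.20 mM; J 1.10 equiv; everything together at the start
- red: G 0.20 mM (fed, over 1.0 min); J 1.10 equiv; all else is in the flask from the start; the feed brings no volume worth counting
- blue: G 0.20 mM; J 1.10 equiv (fed, over 1.0 min); all else is in the flask from the start; the feed brings no volume worth counting
- grey: G 0.20 mM (in portions, 3, over 1.0 min); J 1.10 equiv; first portion at the start, last at 1.0 min

    G + J ⇌ D + Z (K1 = 9.7, k1 = 66 L mol⁻¹ s⁻¹)
    Z + J ⇌ D + X (K2 = 0.36, k2 = 17 L mol⁻¹ s⁻¹)
    X + J ⇌ D + E (K3 = 1.5, k3 = 87 L mol⁻¹ s⁻¹)
    E ⇌ L (K4 = 0.54, k4 = 0.023 s⁻¹)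
    J → Q (k5 = 0.0055 s⁻¹)

1. the best flask by share of E in E plus L; "all alike" if 1.5 percentage points covers them all (teal / red / blue / grey / all alike)
2. share of E in E plus L at the end, teal
3. share of E in E plus L at the end, red
4. share of E in E plus L at the end, blue
5. share of E in E plus L at the end, grey

Each E costs 3 J against 1.10 equiv charged, so J is the limiting reagent for E, and each J has to be booked somewhere. In teal at the start, counting the forward rate of the first step, J goes to G rather than to Q by 2.4 to one, so 29.4% of its flow is booked to Q at that moment. The next entry is J spent on Z: in teal, with the forward rate of the second step alone and concentrations as charged, the half-life of Z is 190 s, longer than the 80 s you wait. For J spent on X, the same kind of half-life, of X by the forward rate of the third step in teal, is shorter, at 36 s. The last entry is E plus L, and there the books close, since turning E into L costs no J. I take that entry as a thin, steady trickle, so [E]/([E]+[L]) becomes a question of the clock.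

So count turnovers. E and L trade at the turnover rate, forward and back added, 0.0656 s⁻¹, which is a relaxation half-life of 10.6 s, and their balance share of E is 64.9%. If the pair is fed steadily with E for a window w, it has seen N turnovers, the rate times w. The share of E then stands above balance by a part of the gap to pure E, which is 35.1%, and that part is one minus exp(−N), all over N. In teal the window is 80 s, so N is 5.25 and the share is 71.6%. In red and grey, G arrives on average at 30.0 s, which leaves a window of 50.0 s, so red gives 75.2% and grey 75.2%; I cannot part those two. In blue, the last of the 3 J an E needs comes from the steady feed on average at 45.0 s, which leaves 35.0 s and a share of 78.7%. My pick is blue.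

The forecast also named blue, with teal 72%, red 75.5%, blue 78% and grey 74%, on the ground that “Feeding delays E formation, most of all when J is fed”; unlike my reckoning, it parts red from grey.

The simulation puts blue first, with teal 73.1%, red 76.3%, blue 80.0% and grey 74.8%.

Now leave teal standing and read it at 2.5 min. The window grows to that time, so the count rises from 5.25 to 9.84 turnovers, and the same reckoning gives a share of 68.5%. That later flask reads 66.7%, less than teal's 73.1%.

The numbers were set for the occasion.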